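Free catalyst moves this chemistry harder than partner does: as read, with their scatter, from noon to summer the loading goes from 0.1 mol% to 0.2 mol% and the loss constant, ln of the inverse fraction left divided by the time, rises from 0.375 h⁻¹ to 0.848 h⁻¹, a factor 2.26, whereas from summer to midnight partner goes from 2 equiv to 4.4 equiv for a rise to 1.07 h⁻¹, a factor 1.26.

| flask | starting material | partner | free catalyst | remark | time |
|---|---|---|---|---|---|
| summer | 0.079 M | 2 equiv | 0.2 mol% | run made earlier |  |
| winter | 0.079 M | 2.8 equiv | 0.2 mol% | run made earlier |  |
| midnight | 0.079 M | 4.4 equiv | 0.2 mol% | run made earlier |  |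
| noon | 0.079 M | 2 equiv | 0.1 mol% | run made earlier |  |
| amber | 0.079 M (fed, over 1.25 h) | 2.00 equiv | 0.2 mol% | all but starting material at the start; starting material goes in evenly over 1.25 h, the run ends at 2.5 h | 2.5 h |
| teal | 0.079 M | 2.00 equiv (fed, over 1.25 h) | 0.2 mol% | a stirred flask in which partner is dosed at a steady rate over 1.25 h without added volume, worked up at 2.5 h | 2.5 h |
| grey | 0.079 M | 2.00 equiv | 0.2 mol% | a closed flask charged with all of it at once and left for 2.5 h | 2.5 h |
| blue | 0.079 M | 2.00 equiv | 0.2 mol% | one stirred flow tank at steady state, fed with the mixture as stated, mean residence time 2.5 h |  |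

summer run (percent of the starting material charged)

| time / h | product / % | starting material / % |
|---|---|---|
| 0.200 | 14 | 89 |
| 0.333 | 20 | 78 |
| 0.500 | 29 | 71 |
| 0.833 | 46 | 53 |
| 1.50 | 70 | 32 |
| 2.50 | 88 | 12 |

winter run (percent of the starting material charged)

| time / min | product / % | starting material / % |
|---|---|---|
| 8.00 | 10 | 87 |
| 12.0 | 17 | 87 |
| 20.0 | 25 | 76 |
| 30.0 | 35 | 63 |
| 50.0 | 53 | 50 |
| 90.0 | 75 | 25 |

midnight run (percent of the starting material charged)

| time / min | product / % | starting material / % |
|---|---|---|
| 6.00 | 12 | 92 |
| 20.0 | 28 | 75 |
| 30.0 | 40 | 61 |
| 50.0 | 61 | 47 |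
| 60.0 | 65 | 36 |
| 90.0 | 82 | 20 |

noon run (percent of the starting material charged)

| time / min | product / % | starting material / % |
|---|---|---|
| 20.0 | 12 | 94 |
| 40.0 | 25 | 81 |
| 50.0 | 25 | 72 |
| 80.0 | 39 | 62 |
| 90.0 | 44 | 57 |

(standard deviation of a reading: 2 percentage points)

- the stated concentrations are those of everything mixed, before any reaction; amounts are the same in each set-up
- the feed brings no volume worth counting
- the earlier runs were made in a closed, stirred flask

1. the set-up with the highest amount of product at the outlet or at the end, in percent of the starting material put in ("none" if the first two lie within 2 percentage points) (amber / teal / grey / blue / none)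
2. amount of product at the outlet or at the end, in percent of the starting material put in, amber
3. amount of product at the outlet or at the end, in percent of the starting material put in, teal
4. amount of product at the outlet or at the end, in percent of the starting material put in, grey
5. amount of product at the outlet or at the end, in percent of the starting material put in, blue

Note for the bench, as an own reckoning. The flask grey holds the summer charge, put in at once, and the last summer readings add up to 100% of the charge, so starting material lost counts as product. The loss constant times the time of stay gives

N = 0.848 h⁻¹ × 2.5 h = 2.12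

which is the number of lifetimes the material gets, a Damköhler number. With a the fraction left, the closed flask grey gives

a = exp(−N) = 0.120

which is the summer reading returned, not a test. In the tank blue, loss k·a equals renewal (1 − a)/τ, and dividing one by the other drops time:

(1 − a)/a = N, so a = 0.320

So this reckoning puts product at 0.880 of the charge in grey at 2.5 h, and at 0.680 at the outlet of the tank blue, which leaves a larger fraction of starting material. The charge of grey stays untouched: starting material fed over 1.25 h in amber gets on average 1.88 h of stay, less than 2.5 h.

The forecast gives amber 78%, teal 79%, grey 87%, blue 66%, and names grey: “Grey is best by a clear margin”.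

The flasks give amber 80.3%, teal 81.0%, grey 88.5%, blue 67.1%; best is grey.

    catalyst intermediate C → spent catalyst (k = 0.0270 min⁻¹)
    catalyst intermediate A ⇌ by-product + catalyst intermediate B (K = 3.70 M, k = 62.0 min⁻¹)
    starting material + catalyst intermediate B → catalyst intermediate C (k = 160 M⁻¹ min⁻¹)
    partner + free catalyst ⇌ catalyst intermediate A (K = 11.0 M⁻¹, k = 99.0 M⁻¹ min⁻¹)
    catalyst intermediate C ⇌ free catalyst + product (K = 0.440 M, k = 1200 min⁻¹)

Grey, with N = 2.12 from summer, falls short of full conversion mainly for want of time: it stands at 88.5% after 2.5 h and at 99.9% when left ten times as long, and the time given accounts for 99.1% of what is missing. With all amounts held, the answer for grey has moved by 5 points at 2.14 h and at 3.03 h.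

In the neighbour flask, grey left until 6.0 h, N becomes 5.09 and exp(−N) gives product at 0.994 of the charge; the computed flask stands at 99.8%.

All runs were generated by integration from invented constants.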